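**Retrosynthetic overview**

1. Ring atoms are numbered C1–C14 in the order of the SMILES string (C1 = methyl-bearing carbon of the Z-alkene, C8 = carbinol carbon, C11 = methyl-bearing carbon of the isolated E-alkene). The only ring, the 14-membered carbocycle, is formed last.
2. The ring is closed at C10–C11 by a one-pot hydroboration/B-alkyl Suzuki–Miyaura macrocyclisation. Enabling feature: C10 lies two carbons from the fully substituted carbinol carbon C8, so it can travel as the terminus of a C9=C10 vinyl group on C8 (no allylic hydrogen, no acidic site) and become a primary alkylborane only at the moment of closure. C11 is sp2 and stores the E geometry of C11=C12 in a bromoalkene.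
3. The open chain is cut at C3–C4, the doubly allylic CH2 of the skipped diene: zirconium-catalysed carboalumination of a C4≡C5 alkyne, then palladium-catalysed coupling with a (Z)-allylic chloride that carries C3–C1 and C14–C11.
4. West half: the methyl-bearing stereocentre comes from (R)-citronellal and C8 from a Sharpless epoxidation. The oxirane CH2 becomes C7 (propargyl opening), the CH2OH becomes C9=C10, and the side-chain alcohol comes from SeO2 oxidation.
5. East half: 2-butyn-1-ol and 3-pentyn-1-ol are joined by Negishi coupling of a Z-iodoalkene, then hydrozirconation/bromination.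

Key step: step 15

Remark on the chemistry: (+)-citronellal is taken as the R enantiomer of high optical purity, and the facial sense of the epoxidation in step 3 is taken from the usual rule for primary allylic alcohols (D-(−)-tartrate gives the 2R oxirane here).

**Route**

Step 1
Reactants: 1 (R)-citronellal
Product: 2 (3R)-3,7-dimethyl-2-methylideneoct-6-enal
Conditions: 37% aq. CH2O, pyrrolidine (10 mol%), EtCO2H (10 mol%), iPrOH, 45 °C
Reagents that add atoms: formaldehyde, C=O
Why: Amine-catalysed Mannich condensation of the enamine of 1 with formaldehyde and loss of the amine (α-methylenation of an aldehyde) should give the 2-methylene aldehyde, and the C3 stereocentre of the chiral pool is kept because the α-branched enal formed is a poor partner for further iminium or dienamine formation.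

Step 2
Reactants: 2 (3R)-3,7-dimethyl-2-methylideneoct-6-enal
Product: 3 (3R)-3,7-dimethyl-2-methylideneoct-6-en-1-ol
Conditions: NaBH4, CeCl3·7H2O, MeOH, 0 °C
Reagents that add atoms: none
Why: Luche reduction should deliver hydride 1,2 to the enal and give the 2-substituted allylic alcohol without touching the alkenes or the stereocentre.

Step 3
Reactants: 3 (3R)-3,7-dimethyl-2-methylideneoct-6-en-1-ol
Product: 4 [(2R)-2-[(2R)-6-methylhept-5-en-2-yl]oxiran-2-yl]methanol
Conditions: Ti(OiPr)4 (10 mol%), D-(−)-diethyl tartrate (12 mol%), t-BuOOH, 4 Å sieves, CH2Cl2, −20 °C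
Reagents that add atoms: tert-butyl hydroperoxide, CC(C)(C)OO
Why: Sharpless asymmetric epoxidation acts only on the allylic alcohol alkene and, with the D-(−)-tartrate ligand, should deliver oxygen under reagent control to the face that makes the oxirane carbon (future C8) R, the neighbouring methyl-bearing centre being too far from titanium to override the catalyst.

Step 4
Reactants: 4 [(2R)-2-[(2R)-6-methylhept-5-en-2-yl]oxiran-2-yl]methanol
Product: 6 (2R,3R)-2-(but-3-yn-1-yl)-3,7-dimethyloct-6-ene-1,2-diol, via C-silylated alkyne diol 5 (not isolated)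
Conditions: Me3SiC≡CCH3 (3 equiv), n-BuLi, TMEDA, THF, −78 → 0 °C; add 4, DMPU, −78 °C → rt; then K2CO3, MeOH, rt
Reagents that add atoms: 1-(trimethylsilyl)propyne, CC#C[Si](C)(C)C
Why: The propargylic lithium reagent should open the 2,2-disubstituted oxirane by SN2 attack at its unsubstituted CH2 (future C7), so that no bond to the quaternary carbinol carbon is broken and its configuration is kept, the silyl group steering the ambident anion to propargyl rather than allenyl attack, and K2CO3/MeOH then removes the C-silyl group (carbanion opening of an epoxide followed by protodesilylation).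

Step 5
Reactants: 6 (2R,3R)-2-(but-3-yn-1-yl)-3,7-dimethyloct-6-ene-1,2-diol
Product: 7 (2R,3R)-2-(but-3-yn-1-yl)-2-hydroxy-3,7-dimethyloct-6-enal
Conditions: SO3·pyridine, DMSO, iPr2NEt, CH2Cl2, 0 °C
Reagents that add atoms: none
Why: Parikh–Doering oxidation should convert only the primary hydroxyl of the 1,2-diol, since the tertiary one cannot be oxidised, and the α-hydroxy aldehyde has no α-hydrogen and cannot epimerise.

Step 6
Reactants: 7 (2R,3R)-2-(but-3-yn-1-yl)-2-hydroxy-3,7-dimethyloct-6-enal
Product: 8 (3S)-3-[(2R)-6-methylhept-5-en-2-yl]hept-1-en-6-yn-3-ol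
Conditions: Ph3PCH3Br (3.5 equiv), KN(SiMe3)2, THF, 0 °C → rt
Reagents that add atoms: methyltriphenylphosphonium bromide, C[P+](c1ccccc1)(c1ccccc1)c1ccccc1.[Br-]
Why: Wittig methylenation with excess ylide, which also covers the hydroxyl and alkyne protons, should turn the aldehyde into the C9=C10 vinyl group without affecting the adjacent carbinol centre.

Step 7
Reactants: 8 (3S)-3-[(2R)-6-methylhept-5-en-2-yl]hept-1-en-6-yn-3-ol
Product: 10 (2E,6R,7S)-7-(but-3-yn-1-yl)-2,6-dimethylnona-2,8-diene-1,7-diol, via enal 9 (not isolated)
Conditions: SeO2 (0.3 equiv), t-BuOOH (3 equiv), salicylic acid (10 mol%), CH2Cl2, 0 °C → rt; then NaBH4, MeOH, 0 °C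
Reagents that add atoms: tert-butyl hydroperoxide, CC(C)(C)OO
Why: SeO2-catalysed allylic oxidation (ene reaction, then [2,3]-sigmatropic shift) should hydroxylate the E-methyl group of the only trisubstituted alkene with E selectivity, the vinyl group having no allylic hydrogen, and the borohydride quench returns any over-oxidised enal to the alcohol.

Step 8
Reactants: 10 (2E,6R,7S)-7-(but-3-yn-1-yl)-2,6-dimethylnona-2,8-diene-1,7-diol
Product: 11 bis(triethylsilyl) ether of 10
Conditions: Et3SiOTf (3 equiv), 2,6-lutidine, CH2Cl2, −78 → 0 °C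
Reagents that add atoms: triethylsilyl trifluoromethanesulfonate, CC[Si](CC)(CC)OS(=O)(=O)C(F)(F)F
Why: The silyl triflate with lutidine should silylate both the primary allylic and the hindered tertiary allylic hydroxyl, so that neither can ionise or bind aluminium, palladium or boron in steps 14 and 15.

Step 9
Reactants: 12 but-2-yn-1-ol
Product: 14 (Z)-3-iodobut-2-en-1-ol, via cyclic alkenylalanate 13 (not isolated)
Conditions: NaAlH2(OCH2CH2OMe)2, THF, 0 °C → rt; then I2, −78 °C → rt
Reagents that add atoms: iodine, II
Why: Alkoxide-directed trans-hydroalumination of the propargylic alcohol should give the five-membered alkenylalanate with aluminium on C3 cis to the CH2O group, and iodinolysis with retention should give the Z-iodoalkene.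

Step 10
Reactants: 15 pent-3-yn-1-ol
Product: 16 5-iodopent-2-yne
Conditions: I2, PPh3, imidazole, CH2Cl2, 0 °C → rt
Reagents that add atoms: iodine, II
Why: Appel-type iodination should convert the primary alcohol into the iodide by SN2 displacement of the oxyphosphonium group.

Step 11
Reactants: 16 5-iodopent-2-yne; 14 (Z)-3-iodobut-2-en-1-ol
Product: 18 (2Z)-3-methyloct-2-en-6-yn-1-ol, via pent-3-ynylzinc iodide 17 (not isolated)
Conditions: Zn dust, LiCl, THF, 40 °C; then 14, Pd(OAc)2 (2 mol%), SPhos (4 mol%), THF, rt
Reagents that add atoms: none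
Why: Zinc insertion into the primary C–I bond and Negishi sp3–sp2 coupling should replace the vinylic iodine with retention, so the new chain stays cis to CH2OH (the Z alkene C1=C2 of the target), alkylzinc halides tolerating the internal alkyne and the free hydroxyl.

Step 12
Reactants: 18 (2Z)-3-methyloct-2-en-6-yn-1-ol
Product: 20 (2Z,6E)-7-bromo-3-methylocta-2,6-dien-1-ol, via alkenylzirconocene 19 (not isolated)
Conditions: Cp2Zr(H)Cl (3 equiv), THF, rt → 45 °C; then NBS, 0 °C
Reagents that add atoms: N-bromosuccinimide, O=C1CCC(=O)N1Br
Why: Syn-hydrozirconation with excess reagent should settle zirconium on the less hindered, methyl-bearing alkyne carbon, and bromination with retention should give the E-bromoalkene, any minor regioisomer being removed at this small-fragment stage; bromide is chosen over iodide so that the halide survives the palladium step 14.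

Step 13
Reactants: 20 (2Z,6E)-7-bromo-3-methylocta-2,6-dien-1-ol
Product: 21 (2Z,6E)-7-bromo-1-chloro-3-methylocta-2,6-diene
Conditions: NCS, Me2S, CH2Cl2, −30 → 0 °C
Reagents that add atoms: N-chlorosuccinimide, O=C1CCC(=O)N1Cl
Why: Corey–Kim chlorination should displace the alkoxysulfonium group by chloride in an SN2 sense, without allylic transposition and without change of the Z geometry.

Step 14
Reactants: 11 bis(triethylsilyl) ether of 10; 21 (2Z,6E)-7-bromo-1-chloro-3-methylocta-2,6-diene
Product: 23 open-chain bromotetraene bis(triethylsilyl) ether, via alkenylalane 22 (not isolated)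
Conditions: AlMe3 (3 equiv), Cp2ZrCl2 (0.3 equiv), CH2Cl2, 0 °C → rt; evaporate; then 21, Pd(PPh3)4 (5 mol%), THF, 0 °C → rt
Reagents that add atoms: trimethylaluminium, C[Al](C)C
Why: Zirconium-catalysed syn-methylalumination of the terminal alkyne (Negishi carboalumination) should put methyl on C5 and aluminium on C4 to give the E-alkenylalane, and palladium-catalysed allyl–alkenyl coupling should join C4 to the primary allylic carbon C3 with retention of both alkene geometries, the allylic chloride adding to zerovalent palladium much faster than the hindered trisubstituted bromoalkene.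

Step 15
Reactants: 23 open-chain bromotetraene bis(triethylsilyl) ether
Product: 25 14-membered triene bis(triethylsilyl) ether, via alkylborane 24 (not isolated)
Conditions: 9-BBN (1.5 equiv), THF, rt; then syringe-pump addition to Pd(dppf)Cl2 (15 mol%), AsPh3 (30 mol%), Cs2CO3 (3 equiv), DMF/THF/H2O, 60 °C, final 1 mM
Reagents that add atoms: none
Why: 9-BBN adds anti-Markovnikov to the only monosubstituted alkene (C9=C10) and puts boron on C10; zerovalent palladium generated from Pd(dppf)Cl2 then inserts into the C11–Br bond, the base-activated primary alkyl group moves from boron to palladium, and reductive elimination forms the C10–C11 bond. The closest known reaction type is the one-pot hydroboration/B-alkyl Suzuki–Miyaura macrocyclisation that closes macrocarbocycles and macrolides at a trisubstituted alkene. The 14-membered carbocycle (C1–C14) is closed end to end by reductive elimination from a 15-membered palladacycle, with the new alkene C11=C12 endocyclic. No stereocentre is created: the E geometry of C11=C12 is handed on from the bromoalkene because oxidative addition and reductive elimination go with retention at sp2 carbon, and C8 and its methyl-bearing neighbour are not touched. The step needs chemoselective hydroboration, which the substrate secures because its other four alkenes are trisubstituted (one deactivated by bromine) and inert to 9-BBN at room temperature, and it needs ring closure to outrun oligomerisation, which slow addition at high dilution and the absence of any second halide or boron site should secure. Boron sits two carbons from the silylated carbinol carbon, so neither β-alkoxy elimination nor neopentyl hindrance should interfere with transmetalation.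

Step 16
Reactants: 25 14-membered triene bis(triethylsilyl) ether
Product: 26 (1R,4E,7Z,11E)-1-[(2R,5E)-7-hydroxy-6-methylhept-5-en-2-yl]-4,8,12-trimethylcyclotetradeca-4,7,11-trien-1-ol (CNP0178561.1)
Conditions: Bu4NF, THF, 0 °C → rt
Reagents that add atoms: none
Why: Fluoride-induced cleavage of both Si–O bonds should free the primary allylic and the tertiary alcohol without touching the three ring alkenes or the stereocentres.

**Compound list**

1 | (R)-citronellal, (3R)-3,7-dimethyloct-6-enal | O=CC[C@H](C)CCC=C(C)C | starting material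
2 | (3R)-3,7-dimethyl-2-methylideneoct-6-enal | O=CC(=C)[C@H](C)CCC=C(C)C | intermediate
3 | (3R)-3,7-dimethyl-2-methylideneoct-6-en-1-ol | OCC(=C)[C@H](C)CCC=C(C)C | intermediate
4 | [(2R)-2-[(2R)-6-methylhept-5-en-2-yl]oxiran-2-yl]methanol | OC[C@]1([C@H](C)CCC=C(C)C)CO1 | intermediate
5 | (2R,3R)-3,7-dimethyl-2-[4-(trimethylsilyl)but-3-yn-1-yl]oct-6-ene-1,2-diol (not isolated) | OC[C@@](O)(CCC#C[Si](C)(C)C)[C@H](C)CCC=C(C)C | intermediate
6 | (2R,3R)-2-(but-3-yn-1-yl)-3,7-dimethyloct-6-ene-1,2-diol | OC[C@@](O)(CCC#C)[C@H](C)CCC=C(C)C | intermediate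
7 | (2R,3R)-2-(but-3-yn-1-yl)-2-hydroxy-3,7-dimethyloct-6-enal | O=C[C@@](O)(CCC#C)[C@H](C)CCC=C(C)C | intermediate
8 | (3S)-3-[(2R)-6-methylhept-5-en-2-yl]hept-1-en-6-yn-3-ol | C=C[C@@](O)(CCC#C)[C@H](C)CCC=C(C)C | intermediate
9 | (2E,6R,7S)-7-(but-3-yn-1-yl)-7-hydroxy-2,6-dimethylnona-2,8-dienal (not isolated) | C=C[C@@](O)(CCC#C)[C@H](C)CC/C=C(\C)C=O | intermediate
10 | (2E,6R,7S)-7-(but-3-yn-1-yl)-2,6-dimethylnona-2,8-diene-1,7-diol | C=C[C@@](O)(CCC#C)[C@H](C)CC/C=C(\C)CO | intermediate
11 | bis(triethylsilyl) ether of 10 | C=C[C@@](O[Si](CC)(CC)CC)(CCC#C)[C@H](C)CC/C=C(\C)CO[Si](CC)(CC)CC | intermediate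
12 | but-2-yn-1-ol | CC#CCO | starting material
13 | sodium salt of the five-membered cyclic (Z)-alkenylalanate from 12 (not isolated) | [Na+].CC1=CCO[Al-]1(OCCOC)OCCOC | intermediate
14 | (Z)-3-iodobut-2-en-1-ol | C/C(I)=C/CO | intermediate
15 | pent-3-yn-1-ol | CC#CCCO | starting material
16 | 5-iodopent-2-yne | CC#CCCI | intermediate
17 | pent-3-ynylzinc iodide (not isolated) | CC#CCC[Zn]I | intermediate
18 | (2Z)-3-methyloct-2-en-6-yn-1-ol | C/C(CCC#CC)=C/CO | intermediate
19 | O-zirconated (E)-alkenylzirconocene chloride from 18, zirconium on the methyl-bearing carbon (not isolated) | C/C(=C\CC/C(C)=C\CO[Zr](Cl)(C1C=CC=C1)C1C=CC=C1)[Zr](Cl)(C1C=CC=C1)C1C=CC=C1 | intermediate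
20 | (2Z,6E)-7-bromo-3-methylocta-2,6-dien-1-ol | C/C(Br)=C\CC/C(C)=C\CO | intermediate
21 | (2Z,6E)-7-bromo-1-chloro-3-methylocta-2,6-diene | C/C(Br)=C\CC/C(C)=C\CCl | intermediate
22 | (E)-alkenyldimethylalane from 11, aluminium on C4 and new methyl on C5 (not isolated) | C[Al](C)/C=C(\C)CC[C@](O[Si](CC)(CC)CC)(C=C)[C@H](C)CC/C=C(\C)CO[Si](CC)(CC)CC | intermediate
23 | open-chain bromotetraene bis(triethylsilyl) ether: (E)-bromoalkene at C11, Z alkene C1=C2, E alkene C4=C5, vinyl group on C8 | C/C(Br)=C\CC/C(C)=C\C/C=C(\C)CC[C@](O[Si](CC)(CC)CC)(C=C)[C@H](C)CC/C=C(\C)CO[Si](CC)(CC)CC | intermediate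
24 | B-alkyl-9-borabicyclo[3.3.1]nonane from 23, boron on C10 (not isolated) | C/C(Br)=C\CC/C(C)=C\C/C=C(\C)CC[C@](O[Si](CC)(CC)CC)(CCB1C2CCCC1CCC2)[C@H](C)CC/C=C(\C)CO[Si](CC)(CC)CC | intermediate
25 | 14-membered triene bis(triethylsilyl) ether (bis-silyl ether of the target) | C/C1=C/C/C=C(\C)CC[C@@](O[Si](CC)(CC)CC)([C@H](C)CC/C=C(\C)CO[Si](CC)(CC)CC)CC/C(C)=C/CC1 | intermediate
26 | (1R,4E,7Z,11E)-1-[(2R,5E)-7-hydroxy-6-methylhept-5-en-2-yl]-4,8,12-trimethylcyclotetradeca-4,7,11-trien-1-ol | C/C1=C/C/C=C(\C)CC[C@@](O)([C@H](C)CC/C=C(\C)CO)CC/C(C)=C/CC1 | target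

**Count and risks**

Total step count: 16. Longest linear sequence: 11 steps (steps 1–8, 14, 15, 16); the east fragment takes steps 9–13.

Steps most likely to fail:

Step 15 (macrocyclisation). Intermolecular coupling may outrun ring closure, the alkylborane may be protodeboronated, or slow oxidative addition into the hindered bromoalkene may leave time for palladium hydride-induced alkene migration in the skipped diene. Fallback, from 23 back to 25, with the organometal made and purified before the coupling: hydroboration of 23 as above and oxidation with NaOH/H2O2 would give the primary alcohol F1. I2, PPh3 and imidazole would give the primary iodide F2. Zinc insertion (Zn, LiCl, THF), which leaves the bromoalkene alone, would give the alkylzinc iodide F3. This would be closed by an intramolecular Negishi coupling (Pd(OAc)2, SPhos, THF, syringe pump, high dilution) to 25.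

Step 14 (fragment union). Zerovalent palladium may also insert into the bromoalkene and cross-link the fragments, methyl may be transferred from aluminium instead of the alkenyl group, or the Z geometry may be lost through isomerisation of the allylpalladium intermediate. Fallback without palladium, from 22 back to 23: iodinolysis of 22 (I2, THF, −30 °C) would give the (E)-alkenyl iodide F4. Iodine–lithium exchange (t-BuLi, Et2O, −78 °C) would give the alkenyllithium F5, and CuI with P(OEt)3 the alkenylcopper reagent F6. This would be alkylated at the primary carbon of the allylic bromide F7, made from 20 with CBr4 and PPh3, to return to 23.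

Step 7 (allylic oxidation). Oxidation may also occur at the propargylic CH2, may run on to the enal and beyond, or the acidic medium may induce allylic transposition of the tertiary vinyl carbinol. Fallback by degradation and olefination, from 8 back to 10: mCPBA (1 equiv, NaHCO3, CH2Cl2, 0 °C) should epoxidise only the electron-rich trisubstituted alkene to give the epoxide F8. HIO4 in aqueous THF would cleave it to the aldehyde F9 (in equilibrium with its lactol). Ph3P=C(CH3)CO2Et would give the (E)-enoate F10, and (i-Bu)2AlH at −78 °C would reduce it to 10.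

**Further compounds**

F1 | step 15 | primary alcohol at C10 from hydroboration–oxidation of 23 | C/C(Br)=C\CC/C(C)=C\C/C=C(\C)CC[C@](O[Si](CC)(CC)CC)(CCO)[C@H](C)CC/C=C(\C)CO[Si](CC)(CC)CC
F2 | step 15 | primary iodide at C10 | C/C(Br)=C\CC/C(C)=C\C/C=C(\C)CC[C@](O[Si](CC)(CC)CC)(CCI)[C@H](C)CC/C=C(\C)CO[Si](CC)(CC)CC
F3 | step 15 | alkylzinc iodide at C10 | C/C(Br)=C\CC/C(C)=C\C/C=C(\C)CC[C@](O[Si](CC)(CC)CC)(CC[Zn]I)[C@H](C)CC/C=C(\C)CO[Si](CC)(CC)CC
F4 | step 14 | (E)-alkenyl iodide at C4 from 22 | I/C=C(\C)CC[C@](O[Si](CC)(CC)CC)(C=C)[C@H](C)CC/C=C(\C)CO[Si](CC)(CC)CC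
F5 | step 14 | (E)-alkenyllithium at C4 | [Li]/C=C(\C)CC[C@](O[Si](CC)(CC)CC)(C=C)[C@H](C)CC/C=C(\C)CO[Si](CC)(CC)CC
F6 | step 14 | (E)-alkenylcopper reagent at C4 | [Cu]/C=C(\C)CC[C@](O[Si](CC)(CC)CC)(C=C)[C@H](C)CC/C=C(\C)CO[Si](CC)(CC)CC
F7 | step 14 | (2Z,6E)-1,7-dibromo-3-methylocta-2,6-diene | C/C(Br)=C\CC/C(C)=C\CBr
F8 | step 7 | epoxide of the trisubstituted alkene of 8 (epimers at the oxirane carbon) | C=C[C@@](O)(CCC#C)[C@H](C)CCC1OC1(C)C
F9 | step 7 | (4R,5S)-5-ethenyl-5-hydroxy-4-methylnon-8-ynal | C=C[C@@](O)(CCC#C)[C@H](C)CCC=O
F10 | step 7 | ethyl (2E,6R,7S)-7-(but-3-yn-1-yl)-7-hydroxy-2,6-dimethylnona-2,8-dienoate | C=C[C@@](O)(CCC#C)[C@H](C)CC/C=C(\C)C(=O)OCC
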